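**Strategy.** The tetrahydrofuran ring (O1, C2–C5) is read as a formal [3+2] adduct of a ketone, O1=C2, carrying the dienyl group and the future CH2O carbon, and a three-carbon unit C3–C4–C5. The nine-membered-ring carbon on C4 that bears the exocyclic methylene is carried as a nitrile: it makes C3 the nucleophilic γ-carbon of an allylindium and C5 a Michael acceptor. One operation therefore forms the tertiary–quaternary bond C2–C3 and the ether bond O1–C5, joining a linalool-derived allylic bromide with a dienyl α-ketoester of a chiral auxiliary. Ring-closing metathesis then closes the (Z)-cyclononene.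

Key step: step 8

Remark: (S)-(+)-linalool and (+)-8-phenylmenthol are taken as commercial. The facial sense of the auxiliary is assumed from the chelate model of its α-ketoesters (attack anti to the stacked phenyl ring); with the opposite sense the antipodal auxiliary would be used. The titanium methylenation reagent of step 10 is drawn with σ-bonded cyclopentadienyl rings and with its bridging chloride as a chloronium–aluminate pair.

Step 1
Reactants: 1 (S)-linalool
Product: 2 (S)-linalyl acetate
Conditions: Ac2O, Et3N, DMAP (cat.), CH2Cl2, 25 °C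
Reagents that add atoms: acetic anhydride, CC(=O)OC(C)=O
Why: DMAP-catalysed acylation masks the tertiary alcohol (the free 4-hydroxy aldehyde of step 2 would close to a lactol) with a group that the hydride of step 11 removes at no extra cost.

Step 2
Reactants: 2 (S)-linalyl acetate
Product: 4 acetoxy aldehyde, via ozonide 3 (not isolated)
Conditions: O3 (1.0 equiv, Sudan red 7B indicator), CH2Cl2, −78 °C; then Me2S, −78 → 25 °C
Reagents that add atoms: ozone, [O-][O+]=O
Why: Chemoselective ozonolysis with reductive work-up: the electron-rich trisubstituted olefin should be cleaved much faster than the vinyl group, which is monosubstituted and deactivated by the allylic acetoxy group.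

Step 3
Reactants: 4 acetoxy aldehyde, 5 acrylonitrile
Product: 6 Baylis–Hillman adduct
Conditions: DABCO (0.5 equiv), acrylonitrile (5 equiv, neat), 25 °C, 3–5 d
Reagents that add atoms: none
Why: Morita–Baylis–Hillman reaction of an aliphatic aldehyde; the new carbinol centre is formed without control and is erased in step 4.

Step 4
Reactants: 6 Baylis–Hillman adduct
Product: 7 allylic bromide
Conditions: NBS, Me2S, CH2Cl2, 0 → 25 °C
Reagents that add atoms: N-bromosuccinimide, O=C1CCC(=O)N1Br
Why: Corey–Kim-type activation of the allylic alcohol and SN2' attack of bromide give the rearranged primary bromide; the (E)-isomer (chain cis to the slim nitrile) should dominate, and the geometry is immaterial because the allylindium of step 8 equilibrates.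

Step 5
Reactants: 8 (+)-8-phenylmenthol
Product: 9 chlorooxoacetate
Conditions: (COCl)2 (3 equiv), CH2Cl2, 0 → 25 °C; evaporation
Reagents that add atoms: oxalyl chloride, O=C(Cl)C(Cl)=O
Why: Mono-acylation of the hindered secondary alcohol by excess oxalyl chloride gives the alkyl chlorooxoacetate.

Step 6
Reactants: 9 chlorooxoacetate
Product: 10 keto ylide
Conditions: Ph3P=CH2 (2.1 equiv, from Ph3PCH3Br and NaN(SiMe3)2), THF, −78 → 0 °C
Reagents that add atoms: methylenetriphenylphosphorane, C=P(c1ccccc1)(c1ccccc1)c1ccccc1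
Why: C-acylation of the non-stabilised ylide by the acid chloride, with the second equivalent of ylide deprotonating the acylphosphonium salt (transylidation), gives the stabilised keto ylide.

Step 7
Reactants: 10 keto ylide, 11 3-methylbut-2-enal
Product: 12 dienyl α-ketoester
Conditions: toluene, 90 °C
Reagents that add atoms: none
Why: Wittig reaction of a stabilised acyl ylide with an enal, which should be (E)-selective.

Step 8
Reactants: 7 allylic bromide, 12 dienyl α-ketoester
Product: 15 tetrahydrofuran nitrile (2R,3S,4R), via allylindium dibromide 13 (not isolated), via homoallylic alcohol 14 (not isolated)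
Conditions: In powder (1.5 equiv), DMF–THF (1:1), 25 °C; then DBU (1.5 equiv), 40 °C, same flask; aq NH4Cl
Reagents that add atoms: none
Why: Indium inserts into the allylic C–Br bond of 7 and the allylindium 13 adds through its γ-carbon (C3) to the ketone carbon (C2) of 12 in a Barbier allylation, after which DBU lets the tertiary alkoxide of 14 add to the α-methylene nitrile (oxa-Michael) to form O1–C5; the closest known reaction types are the indium- or zinc-mediated addition of 2-(bromomethyl)acrylate-type bromides to carbonyl groups and the base-mediated cyclisation of homoallylic alkoxides onto α-substituted acceptor olefins, as known for vinyl sulfones. The only ring closed is the tetrahydrofuran, in the 5-endo-trig mode, which is slow for weak acceptors but is reversible here and should end at the β-alkoxy nitrile because the competing imidate closure is reversible and less favourable. C2 and C3 are set in a chelated Zimmerman–Traxler chair: indium binds the keto and the ester oxygen, so the ester sits axial and the dienyl group equatorial, and the γ-substituent of the equilibrating allylindium prefers to be trans to CH2In (cis to the slim nitrile), hence equatorial, which places the C3 chain cis to the ester and trans to the dienyl group. The absolute sense comes from the auxiliary, whose phenyl ring stacks over the chelated dicarbonyl unit and leaves the Re face of the ketone open, which should give (2R,3S). C4 is formed by protonation α to the nitrile and should equilibrate under DBU to the trans arrangement (4R); it stays correctable at the ketone stage of step 9. The step needs carbonyl addition rather than conjugate addition to the dienone, which allylindium reagents favour, and ring closure rather than retro-allylation, for which the mild amidine base is chosen.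

Step 9
Reactants: 15 tetrahydrofuran nitrile
Product: 17 allyl ketone, via ketimine 16 (not isolated)
Conditions: allylzinc bromide (1.5 equiv, from allyl bromide and Zn dust), THF, 0 → 25 °C; then AcOH/NaOAc buffer (pH 5), H2O, 0 °C
Reagents that add atoms: allylzinc bromide, C=CC[Zn]Br (made in the flask from allyl bromide, C=CCBr, and zinc); water, O
Why: Addition of the allylzinc reagent to the nitrile (the hindered esters should be left) and buffered hydrolysis of the ketimine give the β,γ-unsaturated ketone; C4 is epimerisable here and should settle trans to the C3 chain.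

Step 10
Reactants: 17 allyl ketone
Product: 18 methylene compound
Conditions: Tebbe reagent (Cp2Ti(μ-Cl)(μ-CH2)AlMe2, 1.2 equiv), pyridine (cat.), THF–toluene, −40 → 0 °C
Reagents that add atoms: Tebbe reagent, C[Al-]1(C)C[Ti]([Cl+]1)(C1C=CC=C1)C1C=CC=C1
Why: Tebbe methylenation is non-basic, so the β,γ-enone should neither enolise nor move into conjugation, and at low temperature it is selective for the ketone over the two esters.

Step 11
Reactants: 18 methylene compound
Product: 19 diol
Conditions: LiAlH4 (4 equiv), Et2O, 0 → 35 °C; aq potassium sodium tartrate work-up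
Reagents that add atoms: none
Why: Hydride reduction cleaves the auxiliary ester to the primary alcohol (auxiliary 8 is recovered) and removes the tertiary acetate in the same operation, while the olefins and the diene are inert.

Step 12
Reactants: 19 diol
Product: 20 stearate
Conditions: stearoyl chloride (1.05 equiv), 2,4,6-collidine, CH2Cl2, −20 → 0 °C
Reagents that add atoms: stearoyl chloride, CCCCCCCCCCCCCCCCCC(=O)Cl
Why: Acylation of the primary hydroxyl is far faster than that of the tertiary allylic hydroxyl.

Step 13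
Reactants: 20 stearate
Product: 21 target CNP0274030.1
Conditions: second-generation Grubbs catalyst (10 mol %), 1,4-benzoquinone (20 mol %), CH2Cl2 (1 mM), 40 °C
Reagents that add atoms: none
Why: Ring-closing metathesis between the allyl terminus and the vinyl group of the free tertiary allylic alcohol; the nine-membered ring can hold only the (Z)-olefin, and the 1,1-disubstituted olefin and the internal, conjugated diene olefin next to a quaternary carbon should stay spectators.

**Compound list**

(8-phenylmenthyl = (1S,2R,5S)-5-methyl-2-(2-phenylpropan-2-yl)cyclohexyl)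

1 | (S)-(+)-linalool, (3S)-3,7-dimethylocta-1,6-dien-3-ol | C=C[C@@](C)(O)CCC=C(C)C | starting material
2 | (S)-linalyl acetate, (3S)-3,7-dimethylocta-1,6-dien-3-yl acetate | C=C[C@@](C)(OC(C)=O)CCC=C(C)C | intermediate
3 | ozonide, (3S)-5-(5,5-dimethyl-1,2,4-trioxolan-3-yl)-3-methylpent-1-en-3-yl acetate (both epimers at the trioxolane carbon) | C=C[C@@](C)(OC(C)=O)CCC1OOC(C)(C)O1 | intermediate
4 | (3S)-3-methyl-6-oxohex-1-en-3-yl acetate | C=C[C@@](C)(OC(C)=O)CCC=O | intermediate
5 | acrylonitrile | C=CC#N | starting material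
6 | (3S)-7-cyano-6-hydroxy-3-methylocta-1,7-dien-3-yl acetate (both C6 epimers) | C=C[C@@](C)(OC(C)=O)CCC(O)C(=C)C#N | intermediate
7 | (3S,6E)-7-(bromomethyl)-7-cyano-3-methylhepta-1,6-dien-3-yl acetate | N#C/C(CBr)=C\CC[C@](C)(OC(C)=O)C=C | intermediate
8 | (+)-8-phenylmenthol, (1S,2R,5S)-5-methyl-2-(2-phenylpropan-2-yl)cyclohexan-1-ol | O[C@H]1C[C@@H](C)CC[C@@H]1C(C)(C)c1ccccc1 | starting material
9 | 8-phenylmenthyl chlorooxoacetate | O=C(Cl)C(=O)O[C@H]1C[C@@H](C)CC[C@@H]1C(C)(C)c1ccccc1 | intermediate
10 | 8-phenylmenthyl 2-oxo-3-(triphenyl-λ5-phosphanylidene)propanoate | O=C(C=P(c1ccccc1)(c1ccccc1)c1ccccc1)C(=O)O[C@H]1C[C@@H](C)CC[C@@H]1C(C)(C)c1ccccc1 | intermediate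
11 | 3-methylbut-2-enal | CC(C)=CC=O | starting material
12 | 8-phenylmenthyl (3E)-6-methyl-2-oxohepta-3,5-dienoate | CC(C)=C/C=C/C(=O)C(=O)O[C@H]1C[C@@H](C)CC[C@@H]1C(C)(C)c1ccccc1 | intermediate
13 | [(2E,6S)-6-acetoxy-2-cyano-6-methylocta-2,7-dienyl]indium dibromide (idealised, E/Z-equilibrating) | Br[In](Br)C/C(C#N)=C/CC[C@](C)(OC(C)=O)C=C | intermediate
14 | 8-phenylmenthyl (2R,3E)-2-[(3S,6S)-6-acetoxy-2-cyano-6-methylocta-1,7-dien-3-yl]-2-hydroxy-6-methylhepta-3,5-dienoate | C=C(C#N)[C@H](CC[C@](C)(OC(C)=O)C=C)[C@](O)(/C=C/C=C(C)C)C(=O)O[C@H]1C[C@@H](C)CC[C@@H]1C(C)(C)c1ccccc1 | intermediate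
15 | 8-phenylmenthyl (2R,3S,4R)-3-[(3S)-3-acetoxy-3-methylpent-4-enyl]-4-cyano-2-[(1E)-4-methylpenta-1,3-dienyl]oxolane-2-carboxylate | N#C[C@@H]1CO[C@@](/C=C/C=C(C)C)(C(=O)O[C@H]2C[C@@H](C)CC[C@@H]2C(C)(C)c2ccccc2)[C@H]1CC[C@](C)(OC(C)=O)C=C | intermediate
16 | ketimine, as 15 with 4-(1-iminobut-3-enyl) in place of 4-cyano | C=CCC(=N)[C@@H]1CO[C@@](/C=C/C=C(C)C)(C(=O)O[C@H]2C[C@@H](C)CC[C@@H]2C(C)(C)c2ccccc2)[C@H]1CC[C@](C)(OC(C)=O)C=C | intermediate
17 | 8-phenylmenthyl (2R,3S,4S)-3-[(3S)-3-acetoxy-3-methylpent-4-enyl]-4-(but-3-enoyl)-2-[(1E)-4-methylpenta-1,3-dienyl]oxolane-2-carboxylate | C=CCC(=O)[C@@H]1CO[C@@](/C=C/C=C(C)C)(C(=O)O[C@H]2C[C@@H](C)CC[C@@H]2C(C)(C)c2ccccc2)[C@H]1CC[C@](C)(OC(C)=O)C=C | intermediate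
18 | 8-phenylmenthyl (2R,3S,4R)-3-[(3S)-3-acetoxy-3-methylpent-4-enyl]-2-[(1E)-4-methylpenta-1,3-dienyl]-4-(penta-1,4-dien-2-yl)oxolane-2-carboxylate | C=CCC(=C)[C@@H]1CO[C@@](/C=C/C=C(C)C)(C(=O)O[C@H]2C[C@@H](C)CC[C@@H]2C(C)(C)c2ccccc2)[C@H]1CC[C@](C)(OC(C)=O)C=C | intermediate
19 | (3S)-5-[(2R,3S,4R)-2-(hydroxymethyl)-2-[(1E)-4-methylpenta-1,3-dienyl]-4-(penta-1,4-dien-2-yl)oxolan-3-yl]-3-methylpent-1-en-3-ol | C=CCC(=C)[C@@H]1CO[C@@](/C=C/C=C(C)C)(CO)[C@H]1CC[C@](C)(O)C=C | intermediate
20 | [(2R,3S,4R)-3-[(3S)-3-hydroxy-3-methylpent-4-enyl]-2-[(1E)-4-methylpenta-1,3-dienyl]-4-(penta-1,4-dien-2-yl)oxolan-2-yl]methyl octadecanoate | C=CCC(=C)[C@@H]1CO[C@@](/C=C/C=C(C)C)(COC(=O)CCCCCCCCCCCCCCCCC)[C@H]1CC[C@](C)(O)C=C | intermediate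
21 | CNP0274030.1, [(1R,3aR,6Z,8S,10aS)-8-hydroxy-8-methyl-4-methylidene-1-[(1E)-4-methylpenta-1,3-dienyl]-3,3a,4,5,8,9,10,10a-octahydro-1H-cyclonona[c]furan-1-yl]methyl octadecanoate | C=C1C/C=C\[C@@](C)(O)CC[C@H]2[C@H]1CO[C@@]2(/C=C/C=C(C)C)COC(=O)CCCCCCCCCCCCCCCCC | target

**Step count.** Total: 13 steps. Longest linear sequence: 10 steps (steps 1–4 and 8–13).

**Steps most likely to fail**

Step 8. The 5-endo-trig conjugate addition of the hindered tertiary alkoxide may be too slow, so that retro-allylation or return of the open alcohol competes. Selection between the two faces and the two chair arrangements in the allyl transfer may also be incomplete. Fallback: setting out from homoallylic alcohol 14 (isolated after the indium stage with aq NH4Cl), allylzinc bromide is added to the nitrile and buffered hydrolysis gives the hydroxy α-methylene allyl ketone F1. This much stronger acceptor is closed under acid catalysis (camphorsulfonic acid, CH2Cl2, 0 °C), where 5-endo additions of hydroxy enones proceed through the protonated enone. The product is allyl ketone 17, where the route is rejoined.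

Step 13. Intermolecular metathesis may outrun closure of the strained nine-membered ring, or the ruthenium carbene may close onto the side-chain diene to give a seven-membered ring. Fallback: setting out from allyl ketone 17, the ring is closed before the exocyclic methylene exists and while both hydroxyl functions are still masked (second-generation Hoveyda–Grubbs catalyst, toluene, 80 °C, high dilution). This changes the ring that is closed to a cyclononenone and gives the bicyclic keto ester F2. Tebbe methylenation on the ring gives the bicyclic methylene ester F3, LiAlH4 gives the bicyclic diol F4, and selective stearoylation of its primary hydroxyl leads to target 21.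

Step 9. A second allyl group may add to the metalated ketimine, or the β,γ-double bond may move into conjugation during hydrolysis. Fallback: setting out from nitrile 15, MeMgBr with catalytic CuBr·SMe2 gives the methyl ketone F5; the acetate is cleaved on the way, and the hindered auxiliary ester should survive. Kinetic enolisation on the methyl side (KN(SiMe3)2, 2.2 equiv, −78 °C) and Comins' reagent give the enol triflate F6. A Stille coupling with allyltributylstannane (Pd(PPh3)4, LiCl, THF, 60 °C) gives the skipped diene as the hydroxy ester F7, and LiAlH4 then gives diol 19, where the route is rejoined.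

**Further compounds**

F1 | step 8 | 8-phenylmenthyl (2R,3E)-2-[(3S,6S)-6-acetoxy-2-(but-3-enoyl)-6-methylocta-1,7-dien-3-yl]-2-hydroxy-6-methylhepta-3,5-dienoate | C=CCC(=O)C(=C)[C@H](CC[C@](C)(OC(C)=O)C=C)[C@](O)(/C=C/C=C(C)C)C(=O)O[C@H]1C[C@@H](C)CC[C@@H]1C(C)(C)c1ccccc1
F2 | step 13 | 8-phenylmenthyl (1R,3aS,6Z,8S,10aS)-8-acetoxy-8-methyl-1-[(1E)-4-methylpenta-1,3-dienyl]-4-oxo-3,3a,4,5,8,9,10,10a-octahydro-1H-cyclonona[c]furan-1-carboxylate | O=C1C/C=C\[C@@](C)(OC(C)=O)CC[C@H]2[C@H]1CO[C@@]2(/C=C/C=C(C)C)C(=O)O[C@H]1C[C@@H](C)CC[C@@H]1C(C)(C)c1ccccc1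
F3 | step 13 | 8-phenylmenthyl (1R,3aR,6Z,8S,10aS)-8-acetoxy-8-methyl-4-methylidene-1-[(1E)-4-methylpenta-1,3-dienyl]-3,3a,4,5,8,9,10,10a-octahydro-1H-cyclonona[c]furan-1-carboxylate | C=C1C/C=C\[C@@](C)(OC(C)=O)CC[C@H]2[C@H]1CO[C@@]2(/C=C/C=C(C)C)C(=O)O[C@H]1C[C@@H](C)CC[C@@H]1C(C)(C)c1ccccc1
F4 | step 13 | (1R,3aR,6Z,8S,10aS)-1-(hydroxymethyl)-8-methyl-4-methylidene-1-[(1E)-4-methylpenta-1,3-dienyl]-3,3a,4,5,8,9,10,10a-octahydro-1H-cyclonona[c]furan-8-ol | C=C1C/C=C\[C@@](C)(O)CC[C@H]2[C@H]1CO[C@@]2(/C=C/C=C(C)C)CO
F5 | step 9 | 8-phenylmenthyl (2R,3S,4S)-4-acetyl-3-[(3S)-3-hydroxy-3-methylpent-4-enyl]-2-[(1E)-4-methylpenta-1,3-dienyl]oxolane-2-carboxylate | CC(=O)[C@@H]1CO[C@@](/C=C/C=C(C)C)(C(=O)O[C@H]2C[C@@H](C)CC[C@@H]2C(C)(C)c2ccccc2)[C@H]1CC[C@](C)(O)C=C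
F6 | step 9 | 8-phenylmenthyl (2R,3S,4S)-3-[(3S)-3-hydroxy-3-methylpent-4-enyl]-2-[(1E)-4-methylpenta-1,3-dienyl]-4-[1-(trifluoromethylsulfonyloxy)ethenyl]oxolane-2-carboxylate | C=C(OS(=O)(=O)C(F)(F)F)[C@@H]1CO[C@@](/C=C/C=C(C)C)(C(=O)O[C@H]2C[C@@H](C)CC[C@@H]2C(C)(C)c2ccccc2)[C@H]1CC[C@](C)(O)C=C
F7 | step 9 | 8-phenylmenthyl (2R,3S,4R)-3-[(3S)-3-hydroxy-3-methylpent-4-enyl]-2-[(1E)-4-methylpenta-1,3-dienyl]-4-(penta-1,4-dien-2-yl)oxolane-2-carboxylate | C=CCC(=C)[C@@H]1CO[C@@](/C=C/C=C(C)C)(C(=O)O[C@H]2C[C@@H](C)CC[C@@H]2C(C)(C)c2ccccc2)[C@H]1CC[C@](C)(O)C=C
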